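## Structural features

The target is a (2S)-flavanone. Benzo ring A (C4a, C5, C6, C7, C8, C8a) is fused to the dihydropyranone ring C (O1, C2, C3, C4, C4a, C8a), and ring B, a 3-hydroxy-4,5-dimethoxyphenyl group, is attached at C2 by a single bond. Ring A has methoxy groups on C7 and C8, so C4a, C8a, C8 and C7 are four contiguous substituted carbons; ring B has one free phenol (C3') next to two methyl ethers (C4', C5'). C2 is the only stereocentre: it has no stereogenic neighbour, is benzylic, is bound to O1 and lies β to the C4 carbonyl. This makes it fragile, because base can expel the O1 phenoxide from the C3 enolate (retro-oxa-Michael opening to the 2'-hydroxychalcone) and reclosure racemises C2; the benzylic C2–O1 bond can also be cleaved reductively. The real difficulties are to set C2 in high enantiopurity and keep conditions neutral afterwards, to place the substituents of ring A regiospecifically, and to keep one phenol distinct from four methyl ethers. The key step uses the fact that C4 is a single carbonyl carbon between C4a and C3 and that O1 sits on C8a, ortho to C4a: ring C maps onto a 2-iodophenol (C4a–I, C8a–OH), one molecule of carbon monoxide (C4) and an aryl acetylene (C3, C2 and ring B).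

## Logic of the disconnections

16 ⇒ 15. The O–CH2 bond of a benzyl ether on the C3' oxygen is cut. The free phenol would not pass the base, the palladium chemistry and the oxidant used earlier, so it is carried as an ether that leaves under neutral conditions. The gain is that all earlier intermediates carry only ether oxygens on ring B. The forward step must cleave this benzylic C–O bond without touching the other one (C2–O1) or the C4 carbonyl, and without base.

15 ⇒ 13 (through 14). The C2–H and C3–H bonds are removed, so C2=C3 appears and the only stereocentre disappears. The reason is that 13 is flat, achiral and cannot racemise, so configuration is introduced only after all skeletal bonds exist. The gain is a precursor whose assembly needs no chiral reagent. The forward step must distinguish the two faces of C2=C3 by catalyst control alone and must cope with over-reduction at C4 (14), which is repaired by reoxidation in the same operation.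

13 ⇒ 5 + 9 + 10 (through 12 and 11). Three bonds are cut: O1–C2, then C3–C4 and C4a–C4. The cut is made here because C4 is a lone carbonyl carbon between an arene and a two-carbon unit, with the ring oxygen ortho to it. The gain is the largest of the route: one ring and three skeletal bonds fall away, leaving three pieces, and ring A keeps iodine and hydroxyl on the carbons that were C4a and C8a, which fixes its regiochemistry. The forward step must let carbonyl insertion precede alkyne coupling and must close the six-membered ring at C2, not the five-membered ring at C3.

5 ⇒ 4. The O–CH2 bond of an acetal on the phenolic oxygen is cut (in the backward sense a protecting group is added). A free hydroxyl cannot be present during metalation, and the acetal is also the group that directs it. There is no skeletal gain; the forward step needs acid mild enough to spare the C–I bond.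

4 ⇒ 2 (through 3). The C–I bond ortho to the acetal oxygen is cut, first to C–Li (3) and then to C–H. The reason is that this carbon is the only one ortho to the directing acetal. The gain is a halogen-free arene. The forward step must deprotonate this carbon and not the one ortho to the terminal methoxy group.

2 ⇒ 1. The O–CH2 bond of the acetal is cut, giving the commercial phenol. The forward step is a simple O-alkylation.

9 ⇒ 8. The C≡C bond is cut: the terminal carbon is removed and the ring-bound carbon returns to an aldehyde. Aryl aldehydes with this oxygenation pattern are available, and aryl acetylenes are not. The forward step is a one-carbon homologation that must be mild towards the ethers.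

8 ⇒ 6 + 7. The O–CH2 bond of the benzyl ether is cut, giving two commercial materials. The forward step must alkylate the only acidic group and leave the aldehyde alone.

## Other disconnections considered

Alternative 1: The cut is the aryl ether bond C8a–O1, with the C4 carbonyl hidden as a dioxolane. Forward, the (S)-alcohol A1, which carries the bromoarene of ring A on the ketal carbon, would be closed to the ketal A2 by intramolecular palladium-catalysed C–O coupling (Pd(OAc)2, a bulky di-tert-butyl biaryl phosphine, Cs2CO3); mild acid hydrolysis of A2 would then give 15.
- In its favour: the stereocentre is in place before ring closure and is not touched by it. The ketal removes the enolisable carbonyl, so base cannot racemise C2 by ring opening. Neither pressurised carbon monoxide nor pressurised hydrogen is needed.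
- Against it here: the alkoxide of divalent palladium formed from a secondary benzylic alcohol has a β-hydrogen and can collapse to a ketone with reduction of the arene. The C–Br bond lies between a methoxy group and the quaternary ketal carbon, which slows both oxidative addition and C–O reductive elimination. A1 is costly to reach: it needs a regiodefined bromination of ring A, an enantioselective aldol or carbonyl reduction, and a ketalisation next to a β-oxygen substituent that can eliminate.
- Comparison: alternative 1 is the better on configurational safety, since C2 never sits next to a free ketone until the last step. It is equal in that one catalytic step closes ring C. The chosen plan is the better on convergence and step economy: it forms three bonds in the key step instead of one, and the way to A1 is longer than the ways to 5 and 9 together.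

Alternative 2: The cut removes O1–C2 and C3–C4 together, so ring C is read as the adduct of an ortho-quinone methide (O1, C8a, C4a, C4) and a styrene (C2, C3). Forward, the salicylaldehyde acetal A3 would lose methanol under a chiral N-triflyl phosphoramide to give the 4-methoxy ortho-quinone methide as a chiral ion pair. This would add the ring B styrene A4 in an inverse-demand [4+2] cycloaddition to give the cis-4-methoxyflavan A5.
- In its favour: two bonds, the ring and the C2 stereocentre arise in one catalytic step from two aldehyde-derived pieces (A4 is one Wittig methylenation away from 8). Ring A needs no halogenation, and no gas under pressure is used.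
- Against it here: A5 has the wrong oxidation level at C4, so the methoxy group must be exchanged for hydroxyl and then oxidised to reach 15. The benzylic, ortho-oxygenated C4–O bond that makes this exchange easy can also re-ionise to the quinone methide, and cycloreversion would erode C2. A second stereocentre (C4) is built only to be destroyed. A4 has one para donor but two meta oxygens, so it is a weaker 2π partner than simple 4-alkoxystyrenes.
- Comparison: alternative 2 is equal on convergence and better in that the stereocentre is set in the ring-forming step itself. The chosen plan is better in that its key step gives the correct oxidation level at C4 directly and uses less specialised catalysts. The number of operations after the key step is about the same in both.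

Alternative 3: The cut removes C2–C3 and C4–C4a and keeps O1–C2 as an aryl ether of 1. Ring C becomes an aryloxy carbenium ion (C2) plus a two-carbon ketene acetal (C3, C4). Forward, the racemic α-acetoxy ether A6 would be ionised by a confined chiral Brønsted acid of the imidodiphosphorimidate class. The ion pair would add ketene diethyl acetal A7 at C2, and the resulting dialkoxycarbenium ion would close onto C4a of ring A (para to the C7 methoxy group) in a Friedel–Crafts step to give the flavanone diethyl ketal A8. Mild acid would hydrolyse A8 to 15.
- In its favour: it is stereoconvergent, since both enantiomers of A6 feed one ion pair. It starts from 1 and 8 with no halogenation, directed metalation or protecting group on ring A. The product has the right oxidation level and is masked against racemisation. No pressure equipment is needed, and on paper it is the shortest of the four plans.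
- Against it here: the cation is stabilised by the aryloxy oxygen and by the electron-rich ring B, so it is long-lived and loosely paired, which works against enantiocontrol. The second bond formation must outrun loss of an ethyl group, which would give an open-chain ester. A6 is acid-labile and releases an aldehyde easily, so it is awkward to make and handle.
- Comparison: alternative 3 is the better on step economy and on avoiding redox adjustment, and equal on convergence. The chosen plan is the better on precedent for each single step with this substitution pattern, and it does not depend on one highly specialised catalyst controlling an unusually stabilised cation.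

Key step: step 6

Assumption: the (R,R) antipode of the carbene precursor is written for step 7; which antipode delivers hydrogen to the Re face of C2 is settled in a trial run, and the (S,S) salt is used if the sense is the opposite.

## Route

Step 1
Reactants: 1 2,3-dimethoxyphenol
Product: 2 1,2-dimethoxy-3-(methoxymethoxy)benzene
Conditions: MOMCl, i-Pr2NEt, CH2Cl2, 0 °C → rt
Reagents that add atoms: chloromethyl methyl ether (MOMCl), COCCl
Why: O-alkylation of the phenol by the reactive α-chloro ether (Williamson-type), with the amine taking up HCl. The acetal is chosen because it directs the metalation of step 2 and leaves under mild acid.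

Step 2
Reactants: 2 1,2-dimethoxy-3-(methoxymethoxy)benzene
Product: 4 1-iodo-3,4-dimethoxy-2-(methoxymethoxy)benzene, via aryllithium 3 (not isolated)
Conditions: n-BuLi, TMEDA, THF, −78 → 0 °C; then I2, THF, −78 °C → rt
Reagents that add atoms: iodine, [I][I]
Why: Directed ortho-metalation: the two acetal oxygens chelate lithium and guide deprotonation to the only carbon ortho to the acetal (C6 of the phenol, the future C4a), in preference to the carbon ortho to the terminal methoxy group, which is a weaker director. The aryllithium 3 is then trapped by iodine.

Step 3
Reactants: 4 1-iodo-3,4-dimethoxy-2-(methoxymethoxy)benzene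
Product: 5 6-iodo-2,3-dimethoxyphenol
Conditions: HCl (2 M), MeOH, rt → 40 °C
Reagents that add atoms: none
Why: Acid-catalysed acetal exchange with methanol frees the phenol. Methyl ethers and the aryl iodide should not react with dilute acid at this temperature.

Step 4
Reactants: 6 3-hydroxy-4,5-dimethoxybenzaldehyde; 7 benzyl bromide
Product: 8 3-(benzyloxy)-4,5-dimethoxybenzaldehyde
Conditions: K2CO3, DMF, rt
Reagents that add atoms: benzyl bromide (compound 7), BrCc1ccccc1
Why: Williamson ether synthesis at the only acidic site; the non-enolisable aldehyde is inert to carbonate. The benzyl ether protects the C3' oxygen through steps 5 to 7 and is removed under neutral conditions at the end.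

Step 5
Reactants: 8 3-(benzyloxy)-4,5-dimethoxybenzaldehyde
Product: 9 1-(benzyloxy)-5-ethynyl-2,3-dimethoxybenzene (3-benzyloxy-4,5-dimethoxyphenylacetylene)
Conditions: dimethyl (1-diazo-2-oxopropyl)phosphonate, K2CO3, MeOH, rt
Reagents that add atoms: dimethyl (1-diazo-2-oxopropyl)phosphonate (Ohira–Bestmann reagent), COP(=O)(OC)C(=[N+]=[N-])C(C)=O
Why: Seyferth–Gilbert homologation in the Ohira–Bestmann form: methanolysis of the acetyl group releases the diazomethylphosphonate anion, which olefinates the aldehyde, loses nitrogen and gives the terminal alkyne by 1,2-shift. Carbonate in methanol is mild enough for an aryl aldehyde that carries benzyl and methyl ethers.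

Step 6
Reactants: 5 6-iodo-2,3-dimethoxyphenol; 9 1-(benzyloxy)-5-ethynyl-2,3-dimethoxybenzene; 10 carbon monoxide
Product: 13 3'-benzyloxy-4',5',7,8-tetramethoxyflavone, via ynone 11 (not isolated), via enaminone 12 (not isolated)
Conditions: PdCl2(PPh3)2 (5 mol %), CO (20 bar), Et2NH, 120 °C, autoclave
Reagents that add atoms: carbon monoxide (compound 10), [C-]#[O+]
Why: Zerovalent palladium, formed from PdCl2(PPh3)2 under carbon monoxide and amine, inserts into the C–I bond of 5, and carbon monoxide then inserts into the aryl–palladium bond to give an aroyl complex of divalent palladium; the electron-rich aryl group migrates readily and 20 bar of carbon monoxide keeps this ahead of direct alkynylation. Amine-assisted transfer of the acetylide of 9 and reductive elimination form C4a–C4 and C3–C4 in the ynone 11. Diethylamine adds to the β-carbon of 11 to give the enaminone 12, and the ortho hydroxyl attacks the same carbon (C2) in a 6-endo-trig addition–elimination that expels diethylamine, forms O1–C2 and closes ring C as the flavone 13. The closest known reaction type is the palladium-catalysed carbonylative coupling of 2-iodophenols with terminal aryl acetylenes in secondary amines, a copper-free carbonylative Sonogashira coupling followed by oxa-Michael ring closure. No stereocentre is formed. Three selectivities are needed: carbonylative over direct coupling (the latter would end in a 2-arylbenzofuran), capture of the aroyl complex by the alkyne and not by diethylamine (amide), and six-membered over five-membered closure (5-exo-dig at C3, aurone); carbon monoxide pressure, the reactivity of the terminal aryl acetylene and the enaminone detour, which leaves C2 as the only electrophilic carbon, should secure them. The regiochemistry of ring A is fixed in the substrate, because iodine and hydroxyl sit on the adjacent carbons that become C4a and C8a. Benzyl and methyl ethers are inert to diethylamine at 120 °C.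

Step 7
Reactants: 13 3'-benzyloxy-4',5',7,8-tetramethoxyflavone
Product: 15 (2S)-3'-benzyloxy-4',5',7,8-tetramethoxyflavanone, via cis-flavan-4-ol 14 (not isolated)
Conditions: Ru(cod)(2-methylallyl)2 (5 mol %), (R,R)-SINpEt·HBF4 [1,3-bis((1R)-1-(naphthalen-1-yl)ethyl)-4,5-dihydroimidazolium tetrafluoroborate] (10 mol %), KOt-Bu (10 mol %), n-hexane, 70 °C; then 13, H2 (100 bar), toluene, rt; filtration through silica; then DMP, CH2Cl2, 0 °C → rt
Reagents that add atoms: none
Why: Enantioselective hydrogenation of the C2=C3 bond of a flavone by a ruthenium complex of a C2-symmetric chiral N-heterocyclic carbene, a reaction type known for flavones and chromones; the carbene pocket selects the Re face of C2 (O1 > C1' > C3), which gives 2S. The same catalyst partly reduces the C4 carbonyl to the alcohol 14 (mainly 2,4-cis expected, its C4 configuration being irrelevant), and Dess–Martin oxidation under non-basic conditions returns all material to the ketone 15 without touching C2. The benzyl ether and the electron-rich benzene rings are not expected to be reduced at room temperature.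

Step 8
Reactants: 15 (2S)-3'-benzyloxy-4',5',7,8-tetramethoxyflavanone
Product: 16 (2S)-3'-hydroxy-4',5',7,8-tetramethoxyflavanone [(2S)-2-(3-hydroxy-4,5-dimethoxyphenyl)-7,8-dimethoxy-2,3-dihydro-4H-chromen-4-one]
Conditions: H2 (1 atm), 10 % Pd/C, EtOAc, rt
Reagents that add atoms: none
Why: Hydrogenolysis of the O-benzyl ether on Pd/C under neutral conditions, so the base-labile C2 centre is never exposed to base. The reaction is stopped after one equivalent of hydrogen to spare the slower-reacting benzylic C2–O1 bond and the C4 carbonyl.

## Compound list

1 | 2,3-dimethoxyphenol | COc1cccc(O)c1OC | starting material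
2 | 1,2-dimethoxy-3-(methoxymethoxy)benzene | COCOc1cccc(OC)c1OC | intermediate
3 | [3,4-dimethoxy-2-(methoxymethoxy)phenyl]lithium | [Li]c1ccc(OC)c(OC)c1OCOC | intermediate
4 | 1-iodo-3,4-dimethoxy-2-(methoxymethoxy)benzene | COCOc1c(I)ccc(OC)c1OC | intermediate
5 | 6-iodo-2,3-dimethoxyphenol | COc1ccc(I)c(O)c1OC | intermediate
6 | 3-hydroxy-4,5-dimethoxybenzaldehyde | COc1cc(C=O)cc(O)c1OC | starting material
7 | benzyl bromide | BrCc1ccccc1 | starting material
8 | 3-(benzyloxy)-4,5-dimethoxybenzaldehyde | COc1cc(C=O)cc(OCc2ccccc2)c1OC | intermediate
9 | 1-(benzyloxy)-5-ethynyl-2,3-dimethoxybenzene | COc1cc(C#C)cc(OCc2ccccc2)c1OC | intermediate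
10 | carbon monoxide | [C-]#[O+] | starting material
11 | 3-[3-(benzyloxy)-4,5-dimethoxyphenyl]-1-(2-hydroxy-3,4-dimethoxyphenyl)prop-2-yn-1-one | COc1cc(C#CC(=O)c2ccc(OC)c(OC)c2O)cc(OCc2ccccc2)c1OC | intermediate
12 | (2E)-3-[3-(benzyloxy)-4,5-dimethoxyphenyl]-3-(diethylamino)-1-(2-hydroxy-3,4-dimethoxyphenyl)prop-2-en-1-one (geometry of no consequence) | CCN(CC)/C(=C/C(=O)c1ccc(OC)c(OC)c1O)c1cc(OC)c(OC)c(OCc2ccccc2)c1 | intermediate
13 | 3'-benzyloxy-4',5',7,8-tetramethoxyflavone [2-(3-benzyloxy-4,5-dimethoxyphenyl)-7,8-dimethoxy-4H-chromen-4-one] | COc1cc(C2=CC(=O)c3ccc(OC)c(OC)c3O2)cc(OCc2ccccc2)c1OC | intermediate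
14 | (2S,4S)-3'-benzyloxy-4',5',7,8-tetramethoxyflavan-4-ol (2,4-cis) | COc1cc([C@@H]2C[C@H](O)c3ccc(OC)c(OC)c3O2)cc(OCc2ccccc2)c1OC | intermediate
15 | (2S)-3'-benzyloxy-4',5',7,8-tetramethoxyflavanone | COc1cc([C@@H]2CC(=O)c3ccc(OC)c(OC)c3O2)cc(OCc2ccccc2)c1OC | intermediate
16 | (2S)-3'-hydroxy-4',5',7,8-tetramethoxyflavanone | COc1cc([C@@H]2CC(=O)c3ccc(OC)c(OC)c3O2)cc(O)c1OC | target

## Step count and least certain steps

Total step count: 8 (step 7 is one operation in two stages with one purification). Longest linear sequence: 6 steps (1, 2, 3, 6, 7, 8 from compound 1); the ring B branch is 5 steps (4, 5, 6, 7, 8).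

Step 6 (key step). The most likely failures are loss of the aroyl complex of divalent palladium to diethylamine (amide formation) or coupling before carbonyl insertion. Both become more likely because oxidative addition into the hindered, electron-rich C–I bond next to a free hydroxyl is slow and the catalyst spends longer in unproductive states. The fallback sets out from 8 and returns at 13. Claisen–Schmidt condensation of 8 with commercially available 1-(2-hydroxy-3,4-dimethoxyphenyl)ethan-1-one F1 (KOH, EtOH, rt) should give the 2'-hydroxychalcone F2. Oxidative cyclisation of F2 with catalytic I2 in DMSO at 130 °C should then give 13. Ring C is built here by aldol condensation, oxa-Michael addition and dehydrogenation, without palladium, 5 or carbon monoxide.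

Step 7. The most likely failure is insufficient discrimination between the two faces of C2=C3, because the 7,8-dimethoxy pattern and the trioxygenated ring B differ sterically and electronically from simple flavones; over-reduction is already absorbed by the oxidation stage. The fallback sets out from 15 of insufficient enantiomeric purity, as step 7 would then deliver it, and returns at 15. Asymmetric transfer hydrogenation with RuCl(p-cymene)(TsDPEN) (the ligand antipode that reduces the 2R ketone faster; HCO2H/Et3N, EtOAc, rt), run to partial conversion, should turn the unwanted (2R)-flavanone F3 into the (2R,4R)-flavan-4-ol F4. F4 is separated by chromatography from unreacted 15. Stereocontrol then rests on a kinetic resolution by a second, independent catalyst and not on face selection at the flat flavone. If the ruthenium carbene catalyst did not turn over at all, the same resolution could be fed with racemic material made from chalcone F2 by ring closure with NaOAc in refluxing EtOH.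

Step 8. The most likely failure is reductive opening of ring C at the benzylic C2–O1 bond, or reduction of the C4 carbonyl, competing with O-debenzylation once the benzyl ether is nearly consumed. The fallback sets out from 13 and returns at 16.
- The benzyl ether is removed at the flavone stage, where no benzylic ring C–O bond and no stereocentre is at risk (H2, Pd/C, EtOAc/THF), to give the phenol F5.
- F5 is silylated (TBSCl, imidazole, DMF) to F6.
- F6 is hydrogenated and reoxidised as in step 7, through the flavan-4-ol F7, to the (2S)-flavanone silyl ether F8.
- F8 is desilylated with Et3N·3HF in THF, a weakly acidic fluoride source that should not open ring C, to give 16.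

Step 2. The most likely failure is competing or incomplete metalation: deprotonation ortho to the terminal methoxy group instead of ortho to the acetal, which would put iodine on the wrong carbon. The fallback sets out from 1 and returns at 5, replacing steps 1 to 3.
- Carbamoylation (Et2NCOCl, K2CO3, MeCN, reflux) gives the aryl diethylcarbamate F9, whose carbonyl oxygen is a much stronger anchor for the base than an ether oxygen.
- s-BuLi/TMEDA in THF at −78 °C followed by I2 gives the 6-iodo carbamate F10; the mixture is kept cold to avoid the anionic ortho-Fries shift.
- Hydrolysis (NaOH, EtOH/H2O, reflux, then acidification) gives 5.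

Further compounds

F1 | step 6 | 1-(2-hydroxy-3,4-dimethoxyphenyl)ethan-1-one | CC(=O)c1ccc(OC)c(OC)c1O
F2 | step 6 | (2E)-3-[3-(benzyloxy)-4,5-dimethoxyphenyl]-1-(2-hydroxy-3,4-dimethoxyphenyl)prop-2-en-1-one | COc1cc(/C=C/C(=O)c2ccc(OC)c(OC)c2O)cc(OCc2ccccc2)c1OC
F3 | step 7 | (2R)-3'-benzyloxy-4',5',7,8-tetramethoxyflavanone | COc1cc([C@H]2CC(=O)c3ccc(OC)c(OC)c3O2)cc(OCc2ccccc2)c1OC
F4 | step 7 | (2R,4R)-3'-benzyloxy-4',5',7,8-tetramethoxyflavan-4-ol | COc1cc([C@H]2C[C@@H](O)c3ccc(OC)c(OC)c3O2)cc(OCc2ccccc2)c1OC
F5 | step 8 | 3'-hydroxy-4',5',7,8-tetramethoxyflavone | COc1cc(C2=CC(=O)c3ccc(OC)c(OC)c3O2)cc(O)c1OC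
F6 | step 8 | 3'-(tert-butyldimethylsilyloxy)-4',5',7,8-tetramethoxyflavone | COc1cc(C2=CC(=O)c3ccc(OC)c(OC)c3O2)cc(O[Si](C)(C)C(C)(C)C)c1OC
F7 | step 8 | (2S,4S)-3'-(tert-butyldimethylsilyloxy)-4',5',7,8-tetramethoxyflavan-4-ol | COc1cc([C@@H]2C[C@H](O)c3ccc(OC)c(OC)c3O2)cc(O[Si](C)(C)C(C)(C)C)c1OC
F8 | step 8 | (2S)-3'-(tert-butyldimethylsilyloxy)-4',5',7,8-tetramethoxyflavanone | COc1cc([C@@H]2CC(=O)c3ccc(OC)c(OC)c3O2)cc(O[Si](C)(C)C(C)(C)C)c1OC
F9 | step 2 | 2,3-dimethoxyphenyl N,N-diethylcarbamate | CCN(CC)C(=O)Oc1cccc(OC)c1OC
F10 | step 2 | 6-iodo-2,3-dimethoxyphenyl N,N-diethylcarbamate | CCN(CC)C(=O)Oc1c(I)ccc(OC)c1OC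
A1 | alternative 1 | (1S)-1-[3-(benzyloxy)-4,5-dimethoxyphenyl]-2-[2-(2-bromo-3,4-dimethoxyphenyl)-1,3-dioxolan-2-yl]ethan-1-ol | COc1cc([C@@H](O)CC2(OCCO2)c2ccc(OC)c(OC)c2Br)cc(OCc2ccccc2)c1OC
A2 | alternative 1 | (2S)-3'-benzyloxy-4',5',7,8-tetramethoxyflavanone ethylene ketal | COc1cc([C@@H]2CC3(OCCO3)c3ccc(OC)c(OC)c3O2)cc(OCc2ccccc2)c1OC
A3 | alternative 2 | 6-(dimethoxymethyl)-2,3-dimethoxyphenol | COC(OC)c1ccc(OC)c(OC)c1O
A4 | alternative 2 | 1-(benzyloxy)-5-ethenyl-2,3-dimethoxybenzene | COc1cc(C=C)cc(OCc2ccccc2)c1OC
A5 | alternative 2 | (2S,4S)-cis-3'-benzyloxy-4,4',5',7,8-pentamethoxyflavan | COc1cc([C@@H]2C[C@H](OC)c3ccc(OC)c(OC)c3O2)cc(OCc2ccccc2)c1OC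
A6 | alternative 3 | [3-(benzyloxy)-4,5-dimethoxyphenyl](2,3-dimethoxyphenoxy)methyl acetate (racemic) | CC(=O)OC(Oc1cccc(OC)c1OC)c1cc(OC)c(OC)c(OCc2ccccc2)c1
A7 | alternative 3 | 1,1-diethoxyethene (ketene diethyl acetal) | C=C(OCC)OCC
A8 | alternative 3 | (2S)-3'-benzyloxy-4,4-diethoxy-4',5',7,8-tetramethoxyflavan | COc1cc([C@@H]2CC(OCC)(OCC)c3ccc(OC)c(OC)c3O2)cc(OCc2ccccc2)c1OC
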